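**Retrosynthetic overview**
1. The target is reached by closing the oxirane last (C14–O onto C15) from a 14-hydroxy-15-tosylate diacid. This comes from 14,15-acetonide 25, which is the C11-deoxygenated form of 11-oxo tetrahydropyran 23.
2. Key disconnection: the C13–C16 (methyl) bond, made by conjugate addition of a methyl cuprate to the ring-B-fused 2,3-dihydro-4H-pyran-4-one 22. The strategy rests on quaternary C13 of ring C (O, C8, C9, C11, C12, C13), whose methyl is anti and whose oxirane carbon C14 is syn to the axial C8 methyl across the ring oxygen.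
3. Ring C is closed through the O–C13 bond by 6-endo cyclisation of β-hydroxy ynone 21, assembled from C11 aldehyde 15 and glycerate-derived alkyne 18.
4. Ring B comes from (S)-carvone: C4 by ester α-methylation, the C10 quaternary centre by enolate alkylation, C11 by methylenation and hydroboration, the C8 hydroxyl by Mukaiyama hydration.
5. Order of ring formation: ring B (chiral pool), ring C (step 14), oxirane (step 21).

Key step: step 15

Remark on numbering: labdane-type locants are used. Ring B is C5–C10; ring C is O, C8, C9, C11, C12, C13; C14/C15 are the dioxolane (later oxirane) carbons; C1–C2 is the acetic arm on C10; C3–C4 is the 2-methylpropanoate unit on C5; C16, C17 and C20 are the methyls on C13, C8 and C10.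

Remark on the chemistry (assumption): both carboxyl groups are carried as tert-butyl esters instead of methyl esters, so 22 and 23 are the di-tert-butyl analogues of the key-step pair. The α,α-disubstituted C3 ester cannot be saponified next to an oxirane, and a tert-butyl ester on C2 resists lactonisation by the C11 hydroxyl. Both are removed with acid before the oxirane is closed.

**Step 1**
Reactants: 1 (S)-carvone
Product: 2 (5S)-2-methyl-5-(2-methyloxiran-2-yl)cyclohex-2-en-1-one (oxirane epimers)
Conditions: mCPBA, CH2Cl2, 0 °C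
Reagents that add atoms: 3-chloroperoxybenzoic acid, OOC(=O)c1cccc(Cl)c1
Why: Prilezhaev epoxidation; the peracid should attack the electron-rich isopropenyl alkene and leave the electron-poor enone alkene alone, and the uncontrolled oxirane centre is erased in steps 2 and 5.

**Step 2**
Reactants: 2 epoxy enone
Product: 3 2-[(1S)-4-methyl-5-oxocyclohex-3-en-1-yl]propanal (α-epimers)
Conditions: BF3·OEt2 (0.3 equiv), CH2Cl2, −78 → −30 °C
Reagents that add atoms: none
Why: Meinwald rearrangement; Lewis-acid opening to the tertiary cation and a 1,2-hydride shift from the CH2–O carbon should give the α-branched aldehyde, whose α-centre is removed in step 5.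

**Step 3**
Reactants: 3 aldehyde
Product: 4 2-[(1S)-4-methyl-5-oxocyclohex-3-en-1-yl]propanoic acid (α-epimers)
Conditions: NaClO2, NaH2PO4, 2-methyl-2-butene, t-BuOH/H2O, rt
Reagents that add atoms: sodium chlorite, [Na+].[O-]Cl=O
Why: Pinnick oxidation should convert the aldehyde to the acid without touching the enone, the hypochlorite being trapped by the alkene scavenger.

**Step 4**
Reactants: 4 acid
Product: 5 tert-butyl 2-[(1S)-4-methyl-5-oxocyclohex-3-en-1-yl]propanoate (α-epimers)
Conditions: tert-butyl 2,2,2-trichloroacetimidate, BF3·OEt2 (cat.), CH2Cl2/cyclohexane, rt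
Reagents that add atoms: tert-butyl 2,2,2-trichloroacetimidate, CC(C)(C)OC(=N)C(Cl)(Cl)Cl
Why: Acid-catalysed O-alkylation of the carboxylic acid by the imidate (tert-butyl cation transfer) should give the tert-butyl ester under conditions the enone tolerates.

**Step 5**
Reactants: 5 keto ester
Product: 7 tert-butyl 2-[(1S)-4,6-dimethyl-5-oxocyclohex-3-en-1-yl]-2-methylpropanoate (C10 epimers), via dilithium bis-enolate 6 (not isolated)
Conditions: LiN(i-Pr)2 (2.2 equiv), THF, −78 °C; MeI (excess), −78 → 0 °C
Reagents that add atoms: iodomethane, CI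
Why: Double enolate alkylation; kinetic deprotonation should give the cross-conjugated ketone enolate and the ester enolate, and MeI quaternises C4 (no stereocentre) and methylates C10 (epimers, erased in step 6), after which the C3 ester has no α-hydrogen left.

**Step 6**
Reactants: 7 methylated keto ester, 8 tert-butyl bromoacetate
Product: 10 tert-butyl 2-[(1R,6S)-6-(1-tert-butoxy-2-methyl-1-oxopropan-2-yl)-1,3-dimethyl-2-oxocyclohex-3-en-1-yl]acetate, via lithium enolate 9 (not isolated)
Conditions: LiN(i-Pr)2, THF, −78 → −20 °C; DMPU; 8, −78 → 0 °C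
Reagents that add atoms: none
Why: Enolate alkylation that builds the C10 quaternary centre; the bulky C5 side chain sits pseudoaxial next to the enolate methyl and screens one face, so the bromoacetate should enter anti to it, placing the acetic arm trans and the methyl cis to the C5 substituent.

**Step 7**
Reactants: 10 keto diester
Product: 11 tert-butyl 2-[(1R,6S)-6-(1-tert-butoxy-2-methyl-1-oxopropan-2-yl)-1,3-dimethyl-2-methylidenecyclohex-3-en-1-yl]acetate
Conditions: Cp2Ti(μ-Cl)(μ-CH2)AlMe2 (Tebbe reagent), pyridine (cat.), THF/toluene, −40 °C → rt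
Reagents that add atoms: Tebbe reagent, written as Cp2Ti=CH2·ClAlMe2, C[Al](C)Cl.C=[Ti](C1C=CC=C1)C1C=CC=C1
Why: Tebbe methylenation; the non-basic titanium methylidene should olefinate the hindered C9 carbonyl through an oxatitanacyclobutane and leave the bulky tert-butyl esters untouched, giving the diene that carries C11.

**Step 8**
Reactants: 11 diene
Product: 13 homoallylic alcohol with CH2OH (C11) on C9 cis to the C10 methyl, via B-alkyl-9-BBN adduct 12 (not isolated)
Conditions: 9-BBN, THF, 0 °C → rt; then 3 M NaOH, 30% H2O2, 0 °C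
Reagents that add atoms: hydrogen peroxide, OO
Why: Hydroboration–oxidation; boron should add to the unhindered terminus C11 and hydrogen to C9 from the face opposite the C10 methyl and the C5 side chain, which leaves C11 cis to the C10 methyl, while the trisubstituted C7=C8 alkene reacts far more slowly with 9-BBN.

**Step 9**
Reactants: 13 homoallylic alcohol
Product: 14 8,11-diol with the C8 hydroxyl trans to C11 and the C8 methyl cis to the C10 methyl
Conditions: Co(acac)2 (20 mol %), PhSiH3, O2 (1 atm), THF, rt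
Reagents that add atoms: dioxygen, O=O
Why: Mukaiyama hydration; hydrogen-atom transfer to C7 gives the tertiary C8 radical in a chair held by the equatorial C5 and C9 substituents, and dioxygen should add anti to the axial C10 methyl, so the C8 hydroxyl is equatorial and the C8 methyl axial.

**Step 10**
Reactants: 14 diol
Product: 15 8-hydroxy C11 aldehyde
Conditions: Dess–Martin periodinane, pyridine, CH2Cl2, 0 °C → rt
Reagents that add atoms: none
Why: Dess–Martin oxidation should take the primary alcohol to the aldehyde under buffered, non-basic conditions that spare the tertiary alcohol and avoid retro-aldol cleavage or elimination.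

**Step 11**
Reactants: 16 methyl (S)-2,2-dimethyl-1,3-dioxolane-4-carboxylate
Product: 18 (R)-4-ethynyl-2,2-dimethyl-1,3-dioxolane, via (S)-glyceraldehyde acetonide 17 (not isolated)
Conditions: i-Bu2AlH, CH2Cl2, −78 °C; then MeOH, K2CO3, dimethyl (1-diazo-2-oxopropyl)phosphonate, 0 °C → rt
Reagents that add atoms: dimethyl (1-diazo-2-oxopropyl)phosphonate, CC(=O)C(=[N+]=[N-])P(=O)(OC)OC
Why: Partial reduction to the aluminium hemiacetal and Ohira–Bestmann (Seyferth–Gilbert) homologation of the aldehyde released in the flask should give the terminal alkyne, with the α-alkoxy centre untouched by any bond change.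

**Step 12**
Reactants: 15 aldehyde, 18 alkyne
Product: 20 propargylic alcohols (C11 epimers), via lithium acetylide 19 (not isolated)
Conditions: 18 (2.5 equiv), n-BuLi, THF, −78 °C; then 15, −78 °C; sat. NH4Cl at −78 °C
Reagents that add atoms: none
Why: 1,2-Addition of the lithium acetylide to the hindered aldehyde should form C11–C12 (one equivalent is consumed by the tertiary hydroxyl); the new carbinol centre is erased in step 13 and the cold quench guards against retro-aldol cleavage.

**Step 13**
Reactants: 20 propargylic alcohols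
Product: 21 β-hydroxy ynone
Conditions: Dess–Martin periodinane, pyridine, CH2Cl2, 0 °C → rt
Reagents that add atoms: none
Why: Dess–Martin oxidation of the secondary propargylic alcohol should give the ynone while the tertiary C8 hydroxyl is inert.

**Step 14**
Reactants: 21 β-hydroxy ynone
Product: 22 di-tert-butyl (5S,8S,9S,10R,14S)-8,13-epoxy-14,15-(isopropylidenedioxy)-11-oxo-2,3-secolabd-12-ene-2,3-dioate
Conditions: AgOTf (10 mol %), CH2Cl2, rt, dark
Reagents that add atoms: none
Why: π-Acid-catalysed 6-endo-dig hydroalkoxylation of the β-hydroxy ynone should close ring C through the O–C13 bond under neutral conditions that avoid retro-aldol cleavage; with C8–O and C9–C11 both equatorial the ring is trans-fused and no new stereocentre is made.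

**Step 15**
Reactants: 22 dihydropyranone
Product: 23 di-tert-butyl (5S,8S,9S,10R,13R,14S)-8,13-epoxy-14,15-(isopropylidenedioxy)-11-oxo-2,3-secolabdane-2,3-dioate
Conditions: Me2CuLi (from MeLi and CuI), BF3·OEt2, Et2O/THF, −78 °C; aq. NH4Cl at −78 °C
Reagents that add atoms: lithium dimethylcuprate, [Li+].C[Cu-]C (made from methyllithium, [Li]C, and CuI)
Why: BF3 coordinates the C11 carbonyl of the vinylogous ester, the cuprate forms a π-complex at C12=C13 and transfers methyl to C13 (C13–C16 bond), and the enolate is protonated at C12 on work-up. The closest known reaction type is the BF3-assisted organocuprate conjugate addition to 2-substituted 2,3-dihydro-4H-pyran-4-ones fused to a decalin, used to make the C13 quaternary centre of 8,13-epoxylabdan-11-ones. No ring is closed in this step. The one new stereocentre, C13, is controlled by the axial C8 methyl, which lies 1,3 to C13 across the ring oxygen on the same face as the C10 methyl; methyl should be delivered to the opposite face, which leaves the dioxolanyl carbon C14 syn to the C8 methyl. The step needs face selectivity at C13 and 1,4- over 1,2-addition: the trans ring fusion set in steps 8, 9 and 14 holds the C8 methyl axial over ring C, the soft cuprate with BF3 activation favours conjugate addition, and C14 (fixed from the chiral pool) can turn its C–O bond away from the reagent. Quenching at −78 °C keeps the enolate from expelling the ring oxygen from C13.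

**Step 16**
Reactants: 23 ketone
Product: 24 C11 tosylhydrazone of 23 (configuration as in 23)
Conditions: TsNHNH2, EtOH, 70 °C
Reagents that add atoms: 4-methylbenzenesulfonohydrazide, Cc1ccc(cc1)S(=O)(=O)NN
Why: Condensation of the C11 ketone with the sulfonyl hydrazide under neutral conditions should keep the acetonide and the tert-butyl esters and change no stereocentre.

**Step 17**
Reactants: 24 tosylhydrazone
Product: 25 di-tert-butyl (5S,8S,9S,10R,13R,14S)-8,13-epoxy-14,15-(isopropylidenedioxy)-2,3-secolabdane-2,3-dioate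
Conditions: catecholborane, CHCl3, 0 °C → rt; then NaOAc·3H2O, reflux
Reagents that add atoms: none
Why: Hydride delivery to the hydrazone carbon followed by acetate-induced loss of sulfinate and dinitrogen (a mild Wolff–Kishner-type deoxygenation) should turn C11 into CH2 without enolising C9 or C12.

**Step 18**
Reactants: 25 acetonide
Product: 26 di-tert-butyl (5S,8S,9S,10R,13R,14S)-8,13-epoxy-14,15-dihydroxy-2,3-secolabdane-2,3-dioate
Conditions: AcOH/H2O (4:1), 40 °C
Reagents that add atoms: none
Why: Aqueous acetic acid should hydrolyse the terminal acetonide while the tert-butyl esters and the ring ether survive; C14 keeps its configuration because no bond to it is broken.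

**Step 19**
Reactants: 26 diol
Product: 27 di-tert-butyl (5S,8S,9S,10R,13R,14S)-8,13-epoxy-14-hydroxy-15-(tosyloxy)-2,3-secolabdane-2,3-dioate
Conditions: TsCl, Et3N, Bu2SnO (5 mol %), CH2Cl2, rt
Reagents that add atoms: 4-methylbenzenesulfonyl chloride, Cc1ccc(cc1)S(Cl)(=O)=O
Why: Stannylene-acetal-catalysed sulfonylation should be selective for the primary C15 hydroxyl of the 1,2-diol and leave the secondary C14 hydroxyl free.

**Step 20**
Reactants: 27 hydroxy tosylate
Product: 28 (5S,8S,9S,10R,13R,14S)-8,13-epoxy-14-hydroxy-15-(tosyloxy)-2,3-secolabdane-2,3-dioic acid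
Conditions: TFA/CH2Cl2 (1:3), 0 °C → rt; evaporation with toluene
Reagents that add atoms: none
Why: Acidolysis of both tert-butyl esters by alkyl–oxygen cleavage is insensitive to the crowding at C3 and should free the two acids while the primary tosylate is stable; any trifluoroacetate formed at the C14 hydroxyl is cleaved in step 21.

**Step 21**
Reactants: 28 hydroxy tosylate diacid
Product: 30 (5S,8S,9S,10R,13R,14S)-8,13:14,15-diepoxy-2,3-secolabdane-2,3-dioic acid (target), via dipotassium salt 29 (not isolated)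
Conditions: K2CO3 (4 equiv), MeOH, 0 °C → rt; then 1 M HCl to pH 4 at 0 °C, EtOAc
Reagents that add atoms: none
Why: Intramolecular Williamson substitution (3-exo-tet); the C14 alkoxide should displace the C15 tosylate so that C14 retains its configuration, the carboxylates being too remote to compete, and careful acidification then gives the epoxy diacid.

**Compound list**
1 | (S)-carvone | CC1=CC[C@@H](CC1=O)C(C)=C | starting material
2 | (5S)-2-methyl-5-(2-methyloxiran-2-yl)cyclohex-2-en-1-one (oxirane epimers) | CC1(CO1)[C@H]2CC=C(C)C(=O)C2 | intermediate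
3 | 2-[(1S)-4-methyl-5-oxocyclohex-3-en-1-yl]propanal (α-epimers) | CC(C=O)[C@H]1CC=C(C)C(=O)C1 | intermediate
4 | 2-[(1S)-4-methyl-5-oxocyclohex-3-en-1-yl]propanoic acid (α-epimers) | CC(C(=O)O)[C@H]1CC=C(C)C(=O)C1 | intermediate
5 | tert-butyl 2-[(1S)-4-methyl-5-oxocyclohex-3-en-1-yl]propanoate (α-epimers) | CC(C(=O)OC(C)(C)C)[C@H]1CC=C(C)C(=O)C1 | intermediate
6 | dilithium bis-enolate of 5 (ketone and ester enolates; not isolated) | [Li+].[Li+].CC(=C([O-])OC(C)(C)C)[C@H]1CC=C(C)C([O-])=C1 | intermediate
7 | tert-butyl 2-[(1S)-4,6-dimethyl-5-oxocyclohex-3-en-1-yl]-2-methylpropanoate (C10 epimers) | CC(C)(C(=O)OC(C)(C)C)[C@H]1CC=C(C)C(=O)C1C | intermediate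
8 | tert-butyl bromoacetate | BrCC(=O)OC(C)(C)C | starting material
9 | lithium enolate of 7 (C9–O, C9=C10; not isolated) | [Li+].CC(C)(C(=O)OC(C)(C)C)[C@H]1CC=C(C)C([O-])=C1C | intermediate
10 | tert-butyl 2-[(1R,6S)-6-(1-tert-butoxy-2-methyl-1-oxopropan-2-yl)-1,3-dimethyl-2-oxocyclohex-3-en-1-yl]acetate (acetic arm trans, C10 methyl cis to the C5 side chain) | CC(C)(C(=O)OC(C)(C)C)[C@H]1CC=C(C)C(=O)[C@]1(C)CC(=O)OC(C)(C)C | intermediate
11 | tert-butyl 2-[(1R,6S)-6-(1-tert-butoxy-2-methyl-1-oxopropan-2-yl)-1,3-dimethyl-2-methylidenecyclohex-3-en-1-yl]acetate | CC(C)(C(=O)OC(C)(C)C)[C@H]1CC=C(C)C(=C)[C@]1(C)CC(=O)OC(C)(C)C | intermediate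
12 | B-alkyl-9-BBN adduct of 11 (boron on C11, H on C9; not isolated) | CC(C)(C(=O)OC(C)(C)C)[C@H]1CC=C(C)[C@@H](CB2C3CCCC2CCC3)[C@]1(C)CC(=O)OC(C)(C)C | intermediate
13 | homoallylic alcohol: ring-B cyclohexene (C7=C8, 8-methyl), C9 bearing CH2OH cis to the C10 methyl, C5 and C10 as in 10 | CC(C)(C(=O)OC(C)(C)C)[C@H]1CC=C(C)[C@@H](CO)[C@]1(C)CC(=O)OC(C)(C)C | intermediate
14 | 8,11-diol: C8 hydroxyl trans to the C9 CH2OH and cis to the C10 acetic arm, C8 methyl cis to the C10 methyl | CC(C)(C(=O)OC(C)(C)C)[C@H]1CC[C@](C)(O)[C@@H](CO)[C@]1(C)CC(=O)OC(C)(C)C | intermediate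
15 | 8-hydroxy C11 aldehyde (configuration as in 14) | CC(C)(C(=O)OC(C)(C)C)[C@H]1CC[C@](C)(O)[C@@H](C=O)[C@]1(C)CC(=O)OC(C)(C)C | intermediate
16 | methyl (S)-2,2-dimethyl-1,3-dioxolane-4-carboxylate | COC(=O)[C@@H]1COC(C)(C)O1 | starting material
17 | (S)-2,2-dimethyl-1,3-dioxolane-4-carbaldehyde (not isolated) | O=C[C@@H]1COC(C)(C)O1 | intermediate
18 | (R)-4-ethynyl-2,2-dimethyl-1,3-dioxolane | C#C[C@@H]1COC(C)(C)O1 | intermediate
19 | lithium acetylide of 18 (not isolated) | [Li+].[C-]#C[C@@H]1COC(C)(C)O1 | intermediate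
20 | propargylic alcohols: 15 with C11 as CH(OH)–C≡C–dioxolanyl (C11 epimers) | CC(C)(C(=O)OC(C)(C)C)[C@H]1CC[C@](C)(O)[C@@H](C(O)C#C[C@@H]2COC(C)(C)O2)[C@]1(C)CC(=O)OC(C)(C)C | intermediate
21 | β-hydroxy ynone: C8–OH, C9–C11(=O)–C12≡C13–dioxolanyl | CC(C)(C(=O)OC(C)(C)C)[C@H]1CC[C@](C)(O)[C@@H](C(=O)C#C[C@@H]2COC(C)(C)O2)[C@]1(C)CC(=O)OC(C)(C)C | intermediate
22 | di-tert-butyl (5S,8S,9S,10R,14S)-8,13-epoxy-14,15-(isopropylidenedioxy)-11-oxo-2,3-secolabd-12-ene-2,3-dioate (key-step precursor) | CC(C)(C)OC(=O)C(C)(C)[C@H]1CC[C@]2(C)OC([C@@H]3COC(C)(C)O3)=CC(=O)[C@H]2[C@]1(C)CC(=O)OC(C)(C)C | intermediate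
23 | di-tert-butyl (5S,8S,9S,10R,13R,14S)-8,13-epoxy-14,15-(isopropylidenedioxy)-11-oxo-2,3-secolabdane-2,3-dioate (key-step product) | CC(C)(C)OC(=O)C(C)(C)[C@H]1CC[C@]2(C)O[C@@](C)([C@@H]3COC(C)(C)O3)CC(=O)[C@H]2[C@]1(C)CC(=O)OC(C)(C)C | intermediate
24 | C11 tosylhydrazone of 23 (configuration as in 23) | CC(C)(C)OC(=O)C(C)(C)[C@H]1CC[C@]2(C)O[C@@](C)([C@@H]3COC(C)(C)O3)CC(=NNS(=O)(=O)c3ccc(C)cc3)[C@H]2[C@]1(C)CC(=O)OC(C)(C)C | intermediate
25 | di-tert-butyl (5S,8S,9S,10R,13R,14S)-8,13-epoxy-14,15-(isopropylidenedioxy)-2,3-secolabdane-2,3-dioate | CC(C)(C)OC(=O)C(C)(C)[C@H]1CC[C@]2(C)O[C@@](C)([C@@H]3COC(C)(C)O3)CC[C@H]2[C@]1(C)CC(=O)OC(C)(C)C | intermediate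
26 | di-tert-butyl (5S,8S,9S,10R,13R,14S)-8,13-epoxy-14,15-dihydroxy-2,3-secolabdane-2,3-dioate | CC(C)(C)OC(=O)C(C)(C)[C@H]1CC[C@]2(C)O[C@@](C)([C@@H](O)CO)CC[C@H]2[C@]1(C)CC(=O)OC(C)(C)C | intermediate
27 | di-tert-butyl (5S,8S,9S,10R,13R,14S)-8,13-epoxy-14-hydroxy-15-(tosyloxy)-2,3-secolabdane-2,3-dioate | CC(C)(C)OC(=O)C(C)(C)[C@H]1CC[C@]2(C)O[C@@](C)([C@@H](O)COS(=O)(=O)c3ccc(C)cc3)CC[C@H]2[C@]1(C)CC(=O)OC(C)(C)C | intermediate
28 | (5S,8S,9S,10R,13R,14S)-8,13-epoxy-14-hydroxy-15-(tosyloxy)-2,3-secolabdane-2,3-dioic acid | CC(C)(C(=O)O)[C@H]1CC[C@]2(C)O[C@@](C)([C@@H](O)COS(=O)(=O)c3ccc(C)cc3)CC[C@H]2[C@]1(C)CC(=O)O | intermediate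
29 | dipotassium salt of the target (not isolated) | [K+].[K+].CC(C)(C(=O)[O-])[C@H]1CC[C@]2(C)O[C@@](C)([C@@H]3CO3)CC[C@H]2[C@]1(C)CC(=O)[O-] | intermediate
30 | (5S,8S,9S,10R,13R,14S)-8,13:14,15-diepoxy-2,3-secolabdane-2,3-dioic acid (CNP0160287.2) | CC(C)(C(=O)O)[C@H]1CC[C@]2(C)O[C@@](C)([C@@H]3CO3)CC[C@H]2[C@]1(C)CC(=O)O | target

Total step count: 21
Longest linear sequence: 20 steps (steps 1–10 and 12–21, from 1)

**Steps most likely to fail**

Step 15 (key step). Facial control at C13 may be incomplete, the methyl may add 1,2 to C11, or the enolate may expel the ring oxygen from C13 and open ring C. The fallback sets out from 22 and returns at 25, so steps 16 and 17 are then not needed. Luche reduction (NaBH4, CeCl3·7H2O, MeOH, −78 °C) should give the 11-hydroxy dihydropyran F7. Acetylation (Ac2O, pyridine, DMAP) gives the allylic acetate F8. Ferrier-type substitution with Me3Al (CH2Cl2, −78 °C) ionises F8 to the ring-C oxocarbenium ion and should deliver methyl to C13, anti to the C8 methyl, to give the Δ11 ether F9 with quaternary C13. Hydrogenation (H2, Pd/C, EtOAc) then gives 25.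

Step 6. C-alkylation at the crowded enolate carbon next to the bulky C5 side chain may be slow, so that proton transfer to the bromoacetate or O-alkylation takes over. The fallback reverses the order of construction, sets out from 1 and returns at 10. Methylation of 1 (LiN(i-Pr)2, MeI) gives 6-methylcarvone F1. Alkylation of its enolate with 8, trans to the small isopropenyl group, gives the quaternary keto ester F2. Epoxidation with mCPBA gives the isopropenyl oxide F3, and Meinwald rearrangement (BF3·OEt2) gives the α-branched aldehyde F4. α-Methylation with t-BuOK and MeI, under which the tert-butyl ester is not enolised, gives the quaternary aldehyde F5. Pinnick oxidation gives the acid F6, and esterification with tert-butyl 2,2,2-trichloroacetimidate gives 10.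

Step 16. Condensation at the hindered C11 carbonyl may stall, and forcing it may epimerise C9 through the ene-hydrazine. The fallback sets out from 23 and returns at 25. Reduction with NaBH4 (MeOH, 0 °C) gives the 11-alcohol F10. 1,1'-Thiocarbonyldiimidazole (DMAP, toluene, 80 °C) gives the O-alkyl imidazole-1-carbothioate F11. Barton–McCombie deoxygenation (Bu3SnH, AIBN, toluene, 100 °C) then gives 25 without any enolisable intermediate.

**Further compounds**
F1 | step 6 | (5S)-2,6-dimethyl-5-(prop-1-en-2-yl)cyclohex-2-en-1-one (6-methylcarvone, C6 epimers) | CC1=CC[C@@H](C(C)C1=O)C(C)=C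
F2 | step 6 | tert-butyl 2-[(1R,6R)-1,3-dimethyl-2-oxo-6-(prop-1-en-2-yl)cyclohex-3-en-1-yl]acetate | CC(=C)[C@H]1CC=C(C)C(=O)[C@]1(C)CC(=O)OC(C)(C)C
F3 | step 6 | isopropenyl oxide of F2 (oxirane epimers) | CC1(CO1)[C@H]2CC=C(C)C(=O)[C@]2(C)CC(=O)OC(C)(C)C
F4 | step 6 | α-branched aldehyde from F3 (C5 bears CH(CH3)CHO, α-epimers) | CC(C=O)[C@H]1CC=C(C)C(=O)[C@]1(C)CC(=O)OC(C)(C)C
F5 | step 6 | quaternary aldehyde (C5 bears C(CH3)2CHO) | CC(C)(C=O)[C@H]1CC=C(C)C(=O)[C@]1(C)CC(=O)OC(C)(C)C
F6 | step 6 | quaternary acid (C5 bears C(CH3)2CO2H) | CC(C)(C(O)=O)[C@H]1CC=C(C)C(=O)[C@]1(C)CC(=O)OC(C)(C)C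
F7 | step 15 | 11-hydroxy dihydropyran from 22 (C11 epimers) | CC(C)(C)OC(=O)C(C)(C)[C@H]1CC[C@]2(C)OC([C@@H]3COC(C)(C)O3)=CC(O)[C@H]2[C@]1(C)CC(=O)OC(C)(C)C
F8 | step 15 | 11-acetoxy dihydropyran (C11 epimers) | CC(C)(C)OC(=O)C(C)(C)[C@H]1CC[C@]2(C)OC([C@@H]3COC(C)(C)O3)=CC(OC(C)=O)[C@H]2[C@]1(C)CC(=O)OC(C)(C)C
F9 | step 15 | Δ11 cyclic ether with quaternary C13 (13-methyl anti to the C8 methyl) | CC(C)(C)OC(=O)C(C)(C)[C@H]1CC[C@]2(C)O[C@@](C)([C@@H]3COC(C)(C)O3)C=C[C@H]2[C@]1(C)CC(=O)OC(C)(C)C
F10 | step 16 | 11-alcohol from 23 (C11 epimers) | CC(C)(C)OC(=O)C(C)(C)[C@H]1CC[C@]2(C)O[C@@](C)([C@@H]3COC(C)(C)O3)CC(O)[C@H]2[C@]1(C)CC(=O)OC(C)(C)C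
F11 | step 16 | O-(C11) imidazole-1-carbothioate of F10 | CC(C)(C)OC(=O)C(C)(C)[C@H]1CC[C@]2(C)O[C@@](C)([C@@H]3COC(C)(C)O3)CC(OC(=S)n3ccnc3)[C@H]2[C@]1(C)CC(=O)OC(C)(C)C
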